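**Retrosynthetic overview**

- Numbering runs from the vinyl end: C1=C2, C10 is the ester carbinol, the oxolane ring is O–C11–C12–C13–C14, and the pentyl group is C15–C19. The palmitate is placed on C10–O last, after exchanging PMB (on C10–O) for TBS (on C13–O).
- The strategy rests on the C13–OH / C14–pentyl pair of the oxolane ring, which are cis to each other and both trans to the C11 side chain. This pattern maps onto the C13=C14 enol ether of a 2-substituted 2,3-dihydrofuran, epoxidised anti to C11 and opened at C14 with same-face transfer of pentyl from tripentylaluminium (forms C13–O and C14–C15).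
- The dihydrofuran is the only ring of the target. It is closed before the key step (O–C14) by molybdenum-catalysed cycloisomerisation of a syn homopropargylic alcohol. The oxirane of the key step is transient.
- C11–C12 and the C11 stereocentre come from chelation-controlled propargylation of an (R)-2-(PMB-oxy) aldehyde. C8–C9 and the C10 stereocentre come from copper-catalysed opening of (R)-trityl glycidyl ether by oct-7-enylmagnesium bromide.

Key step: step 7

Assumption: tripentylaluminium is not treated as a catalogue reagent; it is generated within step 7 from 1-bromopentane through pentylmagnesium bromide and AlCl3 (three C5 units per aluminium) and used as a solution without isolation; dimethyldioxirane (DMDO) is used as a freshly prepared acetone solution; allenyltributylstannane is taken as a purchased reagent.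

**Route**

Step 1
Reactants: 1 8-bromooct-1-ene; 2 (R)-trityl glycidyl ether, (2R)-2-[(trityloxy)methyl]oxirane
Product: 4 (2R)-1-(trityloxy)undec-10-en-2-ol, via oct-7-enylmagnesium bromide 3 (not isolated)
Conditions: Mg, THF, 40 °C; then CuI (10 mol %), 2, THF, −30 → 0 °C; aq NH4Cl
Reagents that add atoms: magnesium, [Mg] (held only in 3)
Why: Copper-catalysed Grignard opening of a terminal epoxide: the organocopper species from 3 should attack the unsubstituted oxirane carbon in SN2 fashion (C8–C9 bond), so the stereocentre of 2 is untouched and becomes C10 (R).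

Step 2
Reactants: 4 (2R)-1-(trityloxy)undec-10-en-2-ol
Product: 5 (10R)-10-[(4-methoxybenzyl)oxy]-11-(trityloxy)undec-1-ene
Conditions: NaH, PMBCl, Bu4NI (cat.), DMF, 0 °C → rt
Reagents that add atoms: 4-methoxybenzyl chloride, COc1ccc(CCl)cc1
Why: Williamson etherification of the secondary alkoxide (iodide-catalysed) should proceed cleanly because the trityl ether and the terminal alkene are inert to base and no bond to the stereocentre is broken.

Step 3
Reactants: 5 (10R)-10-[(4-methoxybenzyl)oxy]-11-(trityloxy)undec-1-ene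
Product: 6 (2R)-2-[(4-methoxybenzyl)oxy]undec-10-en-1-ol
Conditions: TsOH·H2O (10 mol %), MeOH/CH2Cl2 (1:1), 0 °C → rt
Reagents that add atoms: none
Why: Acid-catalysed SN1 detritylation (transetherification to methanol): the trityl cation ionises far more readily than a PMB ether cleaves, so only the primary alcohol should be freed.

Step 4
Reactants: 6 (2R)-2-[(4-methoxybenzyl)oxy]undec-10-en-1-ol
Product: 7 (2R)-2-[(4-methoxybenzyl)oxy]undec-10-enal
Conditions: Dess–Martin periodinane, CH2Cl2, 0 °C → rt; used at once
Reagents that add atoms: none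
Why: Dess–Martin oxidation of the primary alcohol stops at the aldehyde under near-neutral conditions and should not epimerise the α-alkoxy centre or touch the PMB ether and alkene.

Step 5
Reactants: 7 (2R)-2-[(4-methoxybenzyl)oxy]undec-10-enal; 8 allenyltributylstannane
Product: 9 (4R,5R)-5-[(4-methoxybenzyl)oxy]tetradec-13-en-1-yn-4-ol
Conditions: MgBr2·OEt2 (2.5 equiv), CH2Cl2, −20 °C; then 8, −20 °C → rt
Reagents that add atoms: none
Why: Chelation-controlled SE2′ propargylation: MgBr2 bridges the aldehyde and α-PMB-ether oxygens and the allenylstannane should add to the carbonyl face opposite the C9 chain of the five-membered chelate, setting C11 as R (syn to C10–O) and giving the homopropargylic rather than the allenic alcohol.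

Step 6
Reactants: 9 (4R,5R)-5-[(4-methoxybenzyl)oxy]tetradec-13-en-1-yn-4-ol
Product: 10 (2R)-2-{(1R)-1-[(4-methoxybenzyl)oxy]dec-9-en-1-yl}-2,3-dihydrofuran
Conditions: Mo(CO)6 (30 mol %), Me3NO (30 mol %), Et3N/Et2O, rt; Et3N-deactivated silica
Reagents that add atoms: none
Why: Molybdenum-catalysed alkynol cycloisomerisation: the terminal alkyne rearranges to a molybdenum vinylidene, the C11 hydroxyl adds to its electrophilic carbon (C14) and protodemetalation releases the endocyclic enol ether (overall 5-endo closure, O–C14 bond), with C10 and C11 untouched.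

Step 7
Reactants: 10 (2R)-2-{(1R)-1-[(4-methoxybenzyl)oxy]dec-9-en-1-yl}-2,3-dihydrofuran; 11 1-bromopentane
Product: 15 (2S,3S,5R)-5-{(1R)-1-[(4-methoxybenzyl)oxy]dec-9-en-1-yl}-2-pentyloxolan-3-ol, via pentylmagnesium bromide 12 (not isolated), via tripentylaluminium 13 (not isolated), via anti-epoxide 14 (not isolated)
Conditions: (a) 11 (9 equiv), Mg, Et2O, reflux; AlCl3 (3 equiv), 0 °C → rt; hexane, filtration under Ar, exchange into CH2Cl2 (solution of 13); (b) 10, DMDO (1.05 equiv, acetone), CH2Cl2, −78 °C; volatiles off at ≤0 °C; solution of 13 (3 equiv), CH2Cl2, −78 → 0 °C; aq potassium sodium tartrate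
Reagents that add atoms: dimethyldioxirane, CC1(C)OO1; magnesium, [Mg] (held only in 12); aluminium trichloride, Cl[Al](Cl)Cl (aluminium held only in 13)
Why: Three equivalents of pentylmagnesium bromide 12 (Grignard formation from 11) are transmetalated with one of AlCl3 to give tripentylaluminium 13, so three molecules of 11 are spent per molecule of 13 and only one pentyl group of 13 ends up in the product. Dimethyldioxirane transfers oxygen in a concerted spiro transition state to the electron-rich C13=C14 enol ether of 10 on the ring face anti to the branched C11 side chain, giving oxirane 14; 13 then binds the oxirane oxygen, the C14–O bond ionises to an oxolane oxocarbenium/alkoxy(tripentyl)aluminate contact ion pair, and one pentyl group passes from aluminium to C14 on the face that holds the C13–O–Al unit. The closest known reaction type is dimethyldioxirane epoxidation of glycals followed by syn-selective opening of the 1,2-anhydro sugar with a trialkylaluminium reagent to give 1,2-cis C-glycosides. No ring of the target is closed here (the oxolane dates from step 6); the only ring formed is the transient oxirane, by [2+1] oxygen transfer, and it is opened again in the same flask. C13 (S) is controlled by the C11 stereocentre through anti epoxidation and C14 (S) by internal same-face pentyl delivery, so C13–OH and C14–pentyl should end up cis to each other and trans to C11. The step needs the enol ether to be oxidised in preference to the C1=C2 alkene and the PMB ether, which its much higher nucleophilicity towards one equivalent of dioxirane at −78 °C should secure, and it needs syn pentyl transfer to outrun β-hydride transfer and external anti attack, which the tight ion pair in non-coordinating CH2Cl2 at low temperature with excess reagent should secure.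

Step 8
Reactants: 15 (2S,3S,5R)-5-{(1R)-1-[(4-methoxybenzyl)oxy]dec-9-en-1-yl}-2-pentyloxolan-3-ol
Product: 16 tert-butyl{[(2S,3S,5R)-5-{(1R)-1-[(4-methoxybenzyl)oxy]dec-9-en-1-yl}-2-pentyloxolan-3-yl]oxy}dimethylsilane
Conditions: TBSOTf, 2,6-lutidine, CH2Cl2, −78 → 0 °C
Reagents that add atoms: tert-butyldimethylsilyl trifluoromethanesulfonate, CC(C)(C)[Si](C)(C)OS(=O)(=O)C(F)(F)F
Why: O-silylation of the hindered ring alcohol with the silyl triflate/2,6-lutidine pair masks C13–OH without touching any stereocentre, so that only C10–O can be acylated later.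

Step 9
Reactants: 16 tert-butyl{[(2S,3S,5R)-5-{(1R)-1-[(4-methoxybenzyl)oxy]dec-9-en-1-yl}-2-pentyloxolan-3-yl]oxy}dimethylsilane
Product: 17 (1R)-1-[(2R,4S,5S)-4-{[tert-butyl(dimethyl)silyl]oxy}-5-pentyloxolan-2-yl]dec-9-en-1-ol
Conditions: DDQ, CH2Cl2/pH 7 buffer (10:1), 0 °C → rt
Reagents that add atoms: none
Why: Oxidative PMB cleavage (hydride abstraction from the electron-rich benzylic position by DDQ, then hydrolysis of the oxocarbenium ion) should leave the TBS ether, the oxolane and the isolated terminal alkene untouched.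

Step 10
Reactants: 17 (1R)-1-[(2R,4S,5S)-4-{[tert-butyl(dimethyl)silyl]oxy}-5-pentyloxolan-2-yl]dec-9-en-1-ol; 18 hexadecanoyl (palmitoyl) chloride
Product: 19 (1R)-1-[(2R,4S,5S)-4-{[tert-butyl(dimethyl)silyl]oxy}-5-pentyloxolan-2-yl]dec-9-en-1-yl hexadecanoate
Conditions: pyridine, DMAP (cat.), CH2Cl2, 0 °C → rt
Reagents that add atoms: none
Why: DMAP-catalysed acylation (nucleophilic catalysis through the acylpyridinium ion) of the only free hydroxyl should give the C10 palmitate with retention, since the C10–O bond is not broken.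

Step 11
Reactants: 19 (1R)-1-[(2R,4S,5S)-4-{[tert-butyl(dimethyl)silyl]oxy}-5-pentyloxolan-2-yl]dec-9-en-1-yl hexadecanoate
Product: 20 (1R)-1-[(2R,4S,5S)-4-hydroxy-5-pentyloxolan-2-yl]dec-9-en-1-yl hexadecanoate (target)
Conditions: HF·pyridine, pyridine, THF, 0 °C → rt
Reagents that add atoms: none
Why: Fluoride-mediated desilylation with buffered HF·pyridine cleaves only the Si–O bond, and acyl migration from C10–O to C13–O is not expected because the two oxygens lie on opposite ring faces and a seven-membered transition state would be needed.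

**Compound list**

1 | 8-bromooct-1-ene | C=CCCCCCCBr | starting material
2 | (R)-trityl glycidyl ether, (2R)-2-[(trityloxy)methyl]oxirane | C1[C@@H](O1)COC(c2ccccc2)(c2ccccc2)c2ccccc2 | starting material
3 | oct-7-enylmagnesium bromide | C=CCCCCCC[Mg]Br | intermediate (not isolated)
4 | (2R)-1-(trityloxy)undec-10-en-2-ol | C=CCCCCCCC[C@@H](O)COC(c1ccccc1)(c1ccccc1)c1ccccc1 | intermediate
5 | (10R)-10-[(4-methoxybenzyl)oxy]-11-(trityloxy)undec-1-ene | C=CCCCCCCC[C@@H](OCc1ccc(OC)cc1)COC(c1ccccc1)(c1ccccc1)c1ccccc1 | intermediate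
6 | (2R)-2-[(4-methoxybenzyl)oxy]undec-10-en-1-ol | C=CCCCCCCC[C@@H](OCc1ccc(OC)cc1)CO | intermediate
7 | (2R)-2-[(4-methoxybenzyl)oxy]undec-10-enal | C=CCCCCCCC[C@@H](OCc1ccc(OC)cc1)C=O | intermediate
8 | allenyltributylstannane, tributyl(propa-1,2-dienyl)stannane | C=C=C[Sn](CCCC)(CCCC)CCCC | starting material
9 | (4R,5R)-5-[(4-methoxybenzyl)oxy]tetradec-13-en-1-yn-4-ol | C=CCCCCCCC[C@@H](OCc1ccc(OC)cc1)[C@H](O)CC#C | intermediate
10 | (2R)-2-{(1R)-1-[(4-methoxybenzyl)oxy]dec-9-en-1-yl}-2,3-dihydrofuran | C=CCCCCCCC[C@@H](OCc1ccc(OC)cc1)[C@H]1CC=CO1 | intermediate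
11 | 1-bromopentane | CCCCCBr | starting material
12 | pentylmagnesium bromide | CCCCC[Mg]Br | intermediate (not isolated)
13 | tripentylaluminium | CCCCC[Al](CCCCC)CCCCC | intermediate (not isolated)
14 | (1R,3R,5S)-3-{(1R)-1-[(4-methoxybenzyl)oxy]dec-9-en-1-yl}-2,6-dioxabicyclo[3.1.0]hexane (oxirane oxygen anti to the C3 side chain) | C=CCCCCCCC[C@@H](OCc1ccc(OC)cc1)[C@H]1C[C@@H]2O[C@@H]2O1 | intermediate (not isolated)
15 | (2S,3S,5R)-5-{(1R)-1-[(4-methoxybenzyl)oxy]dec-9-en-1-yl}-2-pentyloxolan-3-ol | C=CCCCCCCC[C@@H](OCc1ccc(OC)cc1)[C@H]1C[C@H](O)[C@H](CCCCC)O1 | intermediate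
16 | tert-butyl{[(2S,3S,5R)-5-{(1R)-1-[(4-methoxybenzyl)oxy]dec-9-en-1-yl}-2-pentyloxolan-3-yl]oxy}dimethylsilane | C=CCCCCCCC[C@@H](OCc1ccc(OC)cc1)[C@H]1C[C@H](O[Si](C)(C)C(C)(C)C)[C@H](CCCCC)O1 | intermediate
17 | (1R)-1-[(2R,4S,5S)-4-{[tert-butyl(dimethyl)silyl]oxy}-5-pentyloxolan-2-yl]dec-9-en-1-ol | C=CCCCCCCC[C@@H](O)[C@H]1C[C@H](O[Si](C)(C)C(C)(C)C)[C@H](CCCCC)O1 | intermediate
18 | hexadecanoyl (palmitoyl) chloride | CCCCCCCCCCCCCCCC(=O)Cl | starting material
19 | (1R)-1-[(2R,4S,5S)-4-{[tert-butyl(dimethyl)silyl]oxy}-5-pentyloxolan-2-yl]dec-9-en-1-yl hexadecanoate | C=CCCCCCCC[C@@H](OC(=O)CCCCCCCCCCCCCCC)[C@H]1C[C@H](O[Si](C)(C)C(C)(C)C)[C@H](CCCCC)O1 | intermediate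
20 | (1R)-1-[(2R,4S,5S)-4-hydroxy-5-pentyloxolan-2-yl]dec-9-en-1-yl hexadecanoate | C=CCCCCCCC[C@@H](OC(=O)CCCCCCCCCCCCCCC)[C@H]1C[C@H](O)[C@H](CCCCC)O1 | target

**Step count**

Total step count: 11. Longest linear sequence: 11 steps (steps 1–11); 1-bromopentane 11 enters in step 7, where the aluminium reagent is made and used without isolation.

**Steps most likely to fail**

1. Step 7.
What may go wrong: β-hydride transfer from a pentyl group to the oxocarbenium carbon instead of pentyl transfer (reduction at C14); leakage to external anti attack; incomplete facial discrimination in the epoxidation; capture of the cation by the C10 ether oxygen; or incomplete transmetalation, leaving chloroaluminium species that deliver chloride.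
Fallback (sets out from 10, rejoins the route at 16):
Dihydrofuran 10 would be epoxidised with dimethyldioxirane as before, but the oxirane would be opened in the same flask with methanol. This should give the methyl furanoside (2S,3S,5R)-2-methoxy-5-{(1R)-1-[(4-methoxybenzyl)oxy]dec-9-en-1-yl}oxolan-3-ol F1, whose anomer composition is of no consequence. Silylation (TBSOTf, 2,6-lutidine) gives its tert-butyldimethylsilyl ether F2. F2 is then ionised with BF3·OEt2 in CH2Cl2 at −78 °C in the presence of 2-(trimethylsilyloxy)pent-1-ene F3 (from pentan-2-one, LiN(i-Pr)2, Me3SiCl, THF, −78 °C). This is a Mukaiyama-type C-glycosylation of a five-membered oxocarbenium ion; such ions bearing an adjacent alkoxy or silyloxy group are attacked on the inside face of the envelope that holds that group pseudo-equatorial, which favours the 1,2-cis product. The expected product is 1-[(2S,3S,5R)-3-{[tert-butyl(dimethyl)silyl]oxy}-5-{(1R)-1-[(4-methoxybenzyl)oxy]dec-9-en-1-yl}oxolan-2-yl]pentan-2-one F4. Condensation with TsNHNH2 in EtOH gives the tosylhydrazone F5. Reduction with catecholborane (CHCl3, 0 °C) followed by NaOAc·3H2O at reflux removes the carbonyl oxygen, turns the side chain into pentyl and gives silyl ether 16. This fallback makes C14–C15 without alkyl transfer from aluminium, and it uses no alkene or alkyne that would have to be reduced beside the C1=C2 alkene.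

2. Step 6.
What may go wrong: deactivation of the molybdenum catalyst by oxygen or by coordination of the alkene and ether groups; oligomerisation of the terminal alkyne; and hydrolysis of the acid-sensitive enol ether during isolation.
Fallback (sets out from 9, rejoins the route at 10):
Alkynol 9 would be converted by ruthenium-catalysed cycloisomerisation–oxidation (CpRu(cod)Cl, tri(2-furyl)phosphine, N-hydroxysuccinimide, Bu4NBr, NaHCO3, DMF/H2O, 95 °C) into the γ-lactone (5R)-5-{(1R)-1-[(4-methoxybenzyl)oxy]dec-9-en-1-yl}oxolan-2-one F6. Reduction with i-Bu2AlH in CH2Cl2 at −78 °C gives the lactol (5R)-5-{(1R)-1-[(4-methoxybenzyl)oxy]dec-9-en-1-yl}oxolan-2-ol F7. Dehydration through the lactol methanesulfonate F8 (MsCl, Et3N, CH2Cl2, −40 °C → reflux, not isolated) gives dihydrofuran 10.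

3. Step 5.
What may go wrong: erosion of chelation control (loss of syn selectivity at C11); epimerisation of the α-alkoxy aldehyde before addition; and leakage to the allenyl carbinol.
Fallback (sets out from 3, made from 1 as in step 1; rejoins the route at 9):
Oct-7-enylmagnesium bromide 3 would be added with CuI catalysis (THF, −40 °C) to an excess of purchased (R,R)-1,2:3,4-diepoxybutane (C1O[C@H]1[C@H]1CO1; mutagenic, handled under containment). Opening at one terminal carbon gives the epoxy alcohol (1R)-1-[(2R)-oxiran-2-yl]dec-9-en-1-ol F9. Etherification (NaH, PMBBr, Bu4NI, THF, 0 °C, short contact time to hold back Payne rearrangement) gives (2R)-2-{(1R)-1-[(4-methoxybenzyl)oxy]dec-9-en-1-yl}oxirane F10. Opening of the remaining terminal epoxide with LiC≡CH·H2NCH2CH2NH2 in DMSO at rt gives alkynol 9. Both stereocentres then come from the C2-symmetric diepoxide, whose configuration is retained because only the CH2 termini react, and no diastereoselective carbonyl addition is needed.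

**Further compounds**

F1 | step 7 | (2S,3S,5R)-2-methoxy-5-{(1R)-1-[(4-methoxybenzyl)oxy]dec-9-en-1-yl}oxolan-3-ol | C=CCCCCCCC[C@@H](OCc1ccc(OC)cc1)[C@H]1C[C@H](O)[C@@H](OC)O1
F2 | step 7 | tert-butyl{[(2S,3S,5R)-2-methoxy-5-{(1R)-1-[(4-methoxybenzyl)oxy]dec-9-en-1-yl}oxolan-3-yl]oxy}dimethylsilane | C=CCCCCCCC[C@@H](OCc1ccc(OC)cc1)[C@H]1C[C@H](O[Si](C)(C)C(C)(C)C)[C@@H](OC)O1
F3 | step 7 | 2-(trimethylsilyloxy)pent-1-ene | C=C(CCC)O[Si](C)(C)C
F4 | step 7 | 1-[(2S,3S,5R)-3-{[tert-butyl(dimethyl)silyl]oxy}-5-{(1R)-1-[(4-methoxybenzyl)oxy]dec-9-en-1-yl}oxolan-2-yl]pentan-2-one | C=CCCCCCCC[C@@H](OCc1ccc(OC)cc1)[C@H]1C[C@H](O[Si](C)(C)C(C)(C)C)[C@H](CC(=O)CCC)O1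
F5 | step 7 | 4-methylbenzenesulfonylhydrazone of F4 | C=CCCCCCCC[C@@H](OCc1ccc(OC)cc1)[C@H]1C[C@H](O[Si](C)(C)C(C)(C)C)[C@H](CC(CCC)=NNS(=O)(=O)c2ccc(C)cc2)O1
F6 | step 6 | (5R)-5-{(1R)-1-[(4-methoxybenzyl)oxy]dec-9-en-1-yl}oxolan-2-one | C=CCCCCCCC[C@@H](OCc1ccc(OC)cc1)[C@H]1CCC(=O)O1
F7 | step 6 | (5R)-5-{(1R)-1-[(4-methoxybenzyl)oxy]dec-9-en-1-yl}oxolan-2-ol (anomer mixture) | C=CCCCCCCC[C@@H](OCc1ccc(OC)cc1)[C@H]1CCC(O)O1
F8 | step 6 | (5R)-5-{(1R)-1-[(4-methoxybenzyl)oxy]dec-9-en-1-yl}oxolan-2-yl methanesulfonate (anomer mixture) | C=CCCCCCCC[C@@H](OCc1ccc(OC)cc1)[C@H]1CCC(OS(C)(=O)=O)O1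
F9 | step 5 | (1R)-1-[(2R)-oxiran-2-yl]dec-9-en-1-ol | C=CCCCCCCC[C@@H](O)[C@H]1CO1
F10 | step 5 | (2R)-2-{(1R)-1-[(4-methoxybenzyl)oxy]dec-9-en-1-yl}oxirane | C=CCCCCCCC[C@@H](OCc1ccc(OC)cc1)[C@H]1CO1
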